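## Retrosynthetic overview

1. The acetate and the lactone α-hydroxyl are added last; the exocyclic methylene comes from a ketone, the ketone from an enone, and the enone from a Nozaki–Hiyama–Kishi union of a hydrindadienyl triflate with a side-chain aldehyde that already carries the lactone and both carbon stereocenters of the chain.
2. Side-chain aldehyde: syn-selective organocatalytic Michael addition of methyl 4-oxobutanoate to a silyloxy nitroalkene, then reduction/lactonization and a Nef reaction.
3. Hydrindane: the cyclopentane ring is bought as 2-methylcyclopent-2-en-1-one; CBS reduction and Ireland–Claisen rearrangement set C3a and attach the C4–C5 arm; the cyclohexene ring is then closed in one operation by an anionic [4+2] annulation in which vinyltriphenylphosphonium bromide supplies C6–C7 (Michael addition of the C7a enolate, then intramolecular Wittig reaction at C5).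
4. Enabling feature: in the six-membered carbocycle (C3a, C4, C5, C6, C7, C7a) the atoms C5–C7 are bare methylenes, the quaternary C7a lies alpha to C1 of the five-membered ring (a ketone until the side chain arrives), and C5 hangs on the gem-dimethyl carbon C4, which cannot enolize. C7a can therefore be an enolate carbon, C5 a non-enolizable aldehyde and C6–C7 a traceless two-carbon unit; the residual C5=C6 alkene is removed by the hydrogenation that sets C1.
5. Ring order: cyclopentane (starting material), cyclohexene (step 6), butyrolactone (step 11).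

Key step: step 6

Remark: indane locants are used for the bicyclic core of every intermediate (C1 bears the side chain, C4 the gem-dimethyl group, C7a the angular methyl); in the side chain Ca is the methine bearing the oxymethyl group and C2'–C5' are the lactone carbons (C2' = carbonyl); centers that a later step erases (C2 of 9, the carbinol carbons of 17 and 25) are carried as they form.

## Route

Step 1
Reactants: 1 2-methylcyclopent-2-en-1-one
Product: 2 (1S)-2-methylcyclopent-2-en-1-ol
Conditions: (R)-2-methyl-CBS-oxazaborolidine (10 mol %), BH3·THF, THF, −20 °C; then MeOH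
Reagents that add atoms: none
Why: CBS reduction; with the methyl-substituted alkenyl carbon as the large group, the (R)-oxazaborolidine should by the usual model deliver hydride to the face that gives the (S)-carbinol, the center from which C3a is later derived.

Step 2
Reactants: 2 (1S)-2-methylcyclopent-2-en-1-ol; 3 2-methylpropanoyl chloride
Product: 4 (1S)-2-methylcyclopent-2-en-1-yl 2-methylpropanoate
Conditions: Et3N, DMAP (5 mol %), CH2Cl2, 0 °C
Reagents that add atoms: none
Why: Plain O-acylation of a secondary allylic alcohol under basic, non-ionizing conditions, so the carbinol configuration is retained.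

Step 3
Reactants: 4 (1S)-2-methylcyclopent-2-en-1-yl 2-methylpropanoate
Product: 7 2-methyl-2-[(1R)-2-methylcyclopent-2-en-1-yl]propanoic acid, via silyl ketene acetal 5 (not isolated), via trimethylsilyl ester 6 (not isolated)
Conditions: LiN(iPr)2, THF, −78 °C; TMSCl, −78 → 65 °C; then 1 M HCl
Reagents that add atoms: none
Why: Ireland–Claisen rearrangement; the suprafacial [3,3]-sigmatropic shift across the cyclopentene forms the C3a–C4 bond on the face that carried the oxygen, so the carbinol chirality is transferred to C3a while the quaternary C4 is created.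

Step 4
Reactants: 7 2-methyl-2-[(1R)-2-methylcyclopent-2-en-1-yl]propanoic acid
Product: 8 (1R,2R,3R)-3-(1-hydroxy-2-methylpropan-2-yl)-2-methylcyclopentan-1-ol
Conditions: BH3·THF (4 equiv), THF, 0 → 23 °C; then NaOH, H2O2, H2O, 0 → 40 °C
Reagents that add atoms: hydrogen peroxide, OO
Why: Borane reduces the carboxylic acid to the neopentyl alcohol and hydroborates the trisubstituted alkene with boron at C1 (anti-Markovnikov, syn addition anti to the C3a substituent), and oxidation gives the diol; both new stereocenters are erased in steps 5 and 6.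

Step 5
Reactants: 8 (1R,2R,3R)-3-(1-hydroxy-2-methylpropan-2-yl)-2-methylcyclopentan-1-ol
Product: 9 (2R,3R)-2-methyl-3-(2-methyl-1-oxopropan-2-yl)cyclopentan-1-one
Conditions: (COCl)2, DMSO, CH2Cl2, −78 °C; Et3N, −78 → 0 °C
Reagents that add atoms: none
Why: Swern oxidation converts the primary and the secondary alcohol to aldehyde and ketone in one operation; the aldehyde sits on a quaternary carbon and cannot enolize, and C3a is not alpha to either carbonyl.

Step 6
Reactants: 9 (2R,3R)-2-methyl-3-(2-methyl-1-oxopropan-2-yl)cyclopentan-1-one; 10 ethenyl(triphenyl)phosphonium bromide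
Product: 13 (3aS,7aS)-4,4,7a-trimethyl-2,3,3a,4,7,7a-hexahydro-1H-inden-1-one, via potassium enolate 11 (not isolated), via phosphorus ylide 12 (not isolated)
Conditions: KOtBu (1.05 equiv), THF/t-BuOH, 0.02 M, 0 → 23 °C; then 10 (1.2 equiv), 23 → 65 °C
Reagents that add atoms: none
Why: The base equilibrates 9 to the more substituted C7a enolate 11, which adds in Michael fashion to the vinylphosphonium salt to form the C7–C7a bond and the ylide 12, whose carbon C6 then attacks the C5 aldehyde in an intramolecular Wittig olefination that forms C5=C6 and expels triphenylphosphine oxide. The closest known reaction type is the Schweizer-type vinylphosphonium annulation of carbonyl-tethered enolates, a tandem Michael addition/intramolecular Wittig reaction. The cyclohexene ring closes at the olefination stage by 6-exo-trig attack of the ylide carbon on the aldehyde carbonyl, followed by collapse of the oxaphosphetane to the cis ring alkene. The new quaternary stereocenter C7a is controlled by C3a: the acceptor should approach the planar enolate anti to the bulky tert-alkyl group, so C7 and C4 end up trans and the ring fusion is trans. The step needs the C7a enolate rather than the C2 enolate and freedom from aldol pathways; thermodynamic enolization should secure the former, the aldehyde on quaternary C4 cannot enolize, and aldol closure from C7a (cyclobutanol) or C2 (bridged norbornanol that cannot dehydrate) is strained and reversible. Only the C7a adduct can close an unstrained six-membered ring, so the irreversible Wittig step should drain the productive pathway.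

Step 7
Reactants: 13 (3aS,7aS)-4,4,7a-trimethyl-2,3,3a,4,7,7a-hexahydro-1H-inden-1-one
Product: 14 (3aS,7aS)-3a,7,7-trimethyl-3a,4,7,7a-tetrahydro-1H-inden-3-yl trifluoromethanesulfonate
Conditions: KN(SiMe3)2, THF, −78 °C; PhNTf2, −78 → 0 °C
Reagents that add atoms: N-phenylbis(trifluoromethanesulfonimide), O=S(=O)(N(c1ccccc1)S(=O)(=O)C(F)(F)F)C(F)(F)F
Why: Deprotonation can occur only at C2 because C7a is quaternary, and O-sulfonylation of that enolate gives the C1 alkenyl triflate.

Step 8
Reactants: 15 {[tert-butyl(dimethyl)silyl]oxy}acetaldehyde; 16 nitromethane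
Product: 17 1-{[tert-butyl(dimethyl)silyl]oxy}-3-nitropropan-2-ol (racemic)
Conditions: Et3N (20 mol %), 16 (5 equiv), THF, 0 → 23 °C
Reagents that add atoms: none
Why: Henry (nitroaldol) addition under catalytic base; the racemic carbinol center is removed in step 9.

Step 9
Reactants: 17 1-{[tert-butyl(dimethyl)silyl]oxy}-3-nitropropan-2-ol
Product: 18 tert-butyl(dimethyl){[(2E)-3-nitroprop-2-en-1-yl]oxy}silane
Conditions: MsCl, Et3N, CH2Cl2, −40 → 0 °C
Reagents that add atoms: none
Why: Mesylation and E1cB elimination of the β-nitro alcohol should give the thermodynamically favored (E)-nitroalkene.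

Step 10
Reactants: 18 tert-butyl(dimethyl){[(2E)-3-nitroprop-2-en-1-yl]oxy}silane; 19 methyl 4-oxobutanoate
Product: 20 methyl (3R,4R)-4-({[tert-butyl(dimethyl)silyl]oxy}methyl)-3-formyl-5-nitropentanoate
Conditions: (S)-2-[diphenyl(trimethylsilyloxy)methyl]pyrrolidine (10 mol %), PhCO2H (10 mol %), 19 (1.5 equiv), toluene, 0 → 23 °C
Reagents that add atoms: none
Why: Enamine-catalyzed Michael addition; the (E)-enamine of 19 adds through the acyclic synclinal transition state to the nitroalkene on the face left open by the diaryl(silyloxy)methyl group, which should give the syn adduct and set Ca and C4' as (R,R).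

Step 11
Reactants: 20 methyl (3R,4R)-4-({[tert-butyl(dimethyl)silyl]oxy}methyl)-3-formyl-5-nitropentanoate
Product: 22 (4R)-4-[(2R)-1-{[tert-butyl(dimethyl)silyl]oxy}-3-nitropropan-2-yl]oxolan-2-one, via hydroxy ester 21 (not isolated)
Conditions: NaBH4, MeOH, −20 °C; then TsOH·H2O (5 mol %), CH2Cl2, 23 °C
Reagents that add atoms: none
Why: Chemoselective borohydride reduction of the aldehyde (ester and nitro group untouched) followed by acid-catalyzed lactonization of the γ-hydroxy ester; C4' is fixed before it can epimerize.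

Step 12
Reactants: 22 (4R)-4-[(2R)-1-{[tert-butyl(dimethyl)silyl]oxy}-3-nitropropan-2-yl]oxolan-2-one
Product: 24 (2S)-3-{[tert-butyl(dimethyl)silyl]oxy}-2-[(3R)-5-oxooxolan-3-yl]propanal, via potassium nitronate 23 (not isolated)
Conditions: KOtBu (1.05 equiv), THF, −78 °C; dimethyldioxirane (acetone solution), −78 → 0 °C
Reagents that add atoms: dimethyldioxirane, CC1(C)OO1
Why: Oxidative Nef reaction; the nitronate forms at the most acidic C–H, is oxidized at carbon and collapses to the aldehyde with loss of nitrite, and Ca is not touched because it is beta to nitrogen.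

Step 13
Reactants: 14 (3aS,7aS)-3a,7,7-trimethyl-3a,4,7,7a-tetrahydro-1H-inden-3-yl trifluoromethanesulfonate; 24 (2S)-3-{[tert-butyl(dimethyl)silyl]oxy}-2-[(3R)-5-oxooxolan-3-yl]propanal
Product: 25 (4R)-4-[(2S)-1-{[tert-butyl(dimethyl)silyl]oxy}-3-hydroxy-3-[(3aS,7aS)-3a,7,7-trimethyl-3a,4,7,7a-tetrahydro-1H-inden-3-yl]propan-2-yl]oxolan-2-one (both carbinol epimers)
Conditions: CrCl2 (4 equiv), NiCl2 (2 mol %), DMF, 23 °C
Reagents that add atoms: none
Why: Nozaki–Hiyama–Kishi coupling; the alkenylchromium species formed from the triflate under nickel catalysis adds chemoselectively to the aldehyde and should tolerate the lactone and the epimerizable α-methine, and the new carbinol center is erased in step 14.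

Step 14
Reactants: 25 allylic alcohol (both carbinol epimers)
Product: 26 (4R)-4-[(2S)-1-{[tert-butyl(dimethyl)silyl]oxy}-3-oxo-3-[(3aS,7aS)-3a,7,7-trimethyl-3a,4,7,7a-tetrahydro-1H-inden-3-yl]propan-2-yl]oxolan-2-one
Conditions: Dess–Martin periodinane, CH2Cl2, 0 → 23 °C
Reagents that add atoms: none
Why: Dess–Martin oxidation under non-basic conditions converges both carbinol epimers to one enone without epimerizing Ca.

Step 15
Reactants: 26 enone
Product: 27 (4R)-4-[(2S)-1-{[tert-butyl(dimethyl)silyl]oxy}-3-oxo-3-[(1S,3aS,7aS)-4,4,7a-trimethyloctahydro-1H-inden-1-yl]propan-2-yl]oxolan-2-one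
Conditions: H2 (1 atm), 10% Pd/C, EtOAc, 23 °C
Reagents that add atoms: none
Why: Heterogeneous hydrogenation; the catalyst should approach the C1=C2 enone alkene from the face opposite the angular C7a methyl, so hydrogen enters cis to H3a and the acyl group ends up cis to the methyl (the target's C1 configuration), while the isolated C5=C6 alkene is saturated at the same time.

Step 16
Reactants: 27 saturated ketone
Product: 28 (4R)-4-[(2R)-1-{[tert-butyl(dimethyl)silyl]oxy}-3-[(1R,3aS,7aS)-4,4,7a-trimethyloctahydro-1H-inden-1-yl]but-3-en-2-yl]oxolan-2-one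
Conditions: Zn, CH2Br2, TiCl4, THF, 0 °C (reagent preformed); then 27, CH2Cl2, 0 → 23 °C
Reagents that add atoms: dibromomethane, BrCBr
Why: Takai–Lombardo methylenation; the non-basic zinc/titanium methylene reagent olefinates hindered, enolizable ketones without epimerizing the adjacent methine and should leave the lactone and the silyl ether alone.

Step 17
Reactants: 28 methylene lactone
Product: 30 (3S,4R)-4-[(2R)-1-{[tert-butyl(dimethyl)silyl]oxy}-3-[(1R,3aS,7aS)-4,4,7a-trimethyloctahydro-1H-inden-1-yl]but-3-en-2-yl]-3-hydroxyoxolan-2-one, via potassium lactone enolate 29 (not isolated)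
Conditions: KN(SiMe3)2, THF, −78 °C; 2-(phenylsulfonyl)-3-phenyloxaziridine, −78 °C; aqueous work-up
Reagents that add atoms: 2-(phenylsulfonyl)-3-phenyloxaziridine, O=S(=O)(N1OC1c1ccccc1)c1ccccc1
Why: Enolate oxidation with the Davis oxaziridine; the lactone CH2 is the only acidic site, and the oxidant should attack the enolate face opposite the bulky C4' substituent, setting the trans (3S) hydroxyl.

Step 18
Reactants: 30 silyl-protected hydroxy lactone
Product: 31 (3S,4R)-3-hydroxy-4-[(2R)-1-hydroxy-3-[(1R,3aS,7aS)-4,4,7a-trimethyloctahydro-1H-inden-1-yl]but-3-en-2-yl]oxolan-2-one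
Conditions: HF·pyridine, pyridine, THF, 0 → 23 °C
Reagents that add atoms: none
Why: Buffered fluoride cleavage of the primary silyl ether should spare the lactone, the secondary alcohol and the 1,1-disubstituted alkene.

Step 19
Reactants: 31 diol
Product: 32 [(2R)-2-[(3R,4S)-4-hydroxy-5-oxooxolan-3-yl]-3-[(1R,3aS,7aS)-4,4,7a-trimethyloctahydro-1H-inden-1-yl]but-3-en-1-yl] acetate
Conditions: AcCl (1.1 equiv), 2,4,6-collidine, CH2Cl2, −78 °C
Reagents that add atoms: acetyl chloride, CC(Cl)=O
Why: Chemoselective acylation; the unhindered primary alcohol should react far faster than the secondary α-hydroxy lactone alcohol under acetyl chloride/collidine at low temperature, giving the target.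

## Compound list

1 | 2-methylcyclopent-2-en-1-one | CC1=CCCC1=O | starting material
2 | (1S)-2-methylcyclopent-2-en-1-ol | O[C@H]1CCC=C1C | intermediate
3 | 2-methylpropanoyl chloride | CC(C)C(Cl)=O | starting material
4 | (1S)-2-methylcyclopent-2-en-1-yl 2-methylpropanoate | CC(C)C(=O)O[C@H]1CCC=C1C | intermediate
5 | trimethylsilyl ketene acetal of 4 (not isolated) | CC(C)=C(O[Si](C)(C)C)O[C@H]1CCC=C1C | intermediate
6 | trimethylsilyl 2-methyl-2-[(1R)-2-methylcyclopent-2-en-1-yl]propanoate (not isolated) | C[Si](C)(C)OC(=O)C(C)(C)[C@@H]1CCC=C1C | intermediate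
7 | 2-methyl-2-[(1R)-2-methylcyclopent-2-en-1-yl]propanoic acid | OC(=O)C(C)(C)[C@@H]1CCC=C1C | intermediate
8 | (1R,2R,3R)-3-(1-hydroxy-2-methylpropan-2-yl)-2-methylcyclopentan-1-ol | OCC(C)(C)[C@@H]1CC[C@@H](O)[C@@H]1C | intermediate
9 | (2R,3R)-2-methyl-3-(2-methyl-1-oxopropan-2-yl)cyclopentan-1-one (cis isomer as first formed) | O=CC(C)(C)[C@@H]1CCC(=O)[C@@H]1C | intermediate
10 | ethenyl(triphenyl)phosphonium bromide | C=C[P+](c1ccccc1)(c1ccccc1)c1ccccc1.[Br-] | starting material
11 | potassium (3R)-2-methyl-3-(2-methyl-1-oxopropan-2-yl)cyclopent-1-en-1-olate (not isolated) | [K+].[O-]C1=C(C)[C@@H](CC1)C(C)(C)C=O | intermediate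
12 | {2-[(1S,2S)-1-methyl-2-(2-methyl-1-oxopropan-2-yl)-5-oxocyclopentyl]ethylidene}(triphenyl)phosphorane (not isolated) | O=CC(C)(C)[C@@H]1CCC(=O)[C@@]1(C)CC=P(c1ccccc1)(c1ccccc1)c1ccccc1 | intermediate
13 | (3aS,7aS)-4,4,7a-trimethyl-2,3,3a,4,7,7a-hexahydro-1H-inden-1-one | O=C1CC[C@H]2C(C)(C)C=CC[C@]12C | intermediate
14 | (3aS,7aS)-3a,7,7-trimethyl-3a,4,7,7a-tetrahydro-1H-inden-3-yl trifluoromethanesulfonate | O=S(=O)(OC1=CC[C@H]2C(C)(C)C=CC[C@]12C)C(F)(F)F | intermediate
15 | {[tert-butyl(dimethyl)silyl]oxy}acetaldehyde | CC(C)(C)[Si](C)(C)OCC=O | starting material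
16 | nitromethane | C[N+](=O)[O-] | starting material
17 | 1-{[tert-butyl(dimethyl)silyl]oxy}-3-nitropropan-2-ol (racemic) | CC(C)(C)[Si](C)(C)OCC(O)C[N+](=O)[O-] | intermediate
18 | tert-butyl(dimethyl){[(2E)-3-nitroprop-2-en-1-yl]oxy}silane | CC(C)(C)[Si](C)(C)OC/C=C/[N+](=O)[O-] | intermediate
19 | methyl 4-oxobutanoate | COC(=O)CCC=O | starting material
20 | methyl (3R,4R)-4-({[tert-butyl(dimethyl)silyl]oxy}methyl)-3-formyl-5-nitropentanoate | O=C[C@H](CC(=O)OC)[C@@H](CO[Si](C)(C)C(C)(C)C)C[N+](=O)[O-] | intermediate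
21 | methyl (3R,4R)-4-({[tert-butyl(dimethyl)silyl]oxy}methyl)-3-(hydroxymethyl)-5-nitropentanoate (not isolated) | OC[C@H](CC(=O)OC)[C@@H](CO[Si](C)(C)C(C)(C)C)C[N+](=O)[O-] | intermediate
22 | (4R)-4-[(2R)-1-{[tert-butyl(dimethyl)silyl]oxy}-3-nitropropan-2-yl]oxolan-2-one | [O-][N+](=O)C[C@H](CO[Si](C)(C)C(C)(C)C)[C@@H]1COC(=O)C1 | intermediate
23 | potassium nitronate of 22 (not isolated) | [K+].[O-][N+]([O-])=C[C@H](CO[Si](C)(C)C(C)(C)C)[C@@H]1COC(=O)C1 | intermediate
24 | (2S)-3-{[tert-butyl(dimethyl)silyl]oxy}-2-[(3R)-5-oxooxolan-3-yl]propanal | O=C[C@H](CO[Si](C)(C)C(C)(C)C)[C@@H]1COC(=O)C1 | intermediate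
25 | (4R)-4-[(2S)-1-{[tert-butyl(dimethyl)silyl]oxy}-3-hydroxy-3-[(3aS,7aS)-3a,7,7-trimethyl-3a,4,7,7a-tetrahydro-1H-inden-3-yl]propan-2-yl]oxolan-2-one (both carbinol epimers) | OC(C1=CC[C@H]2C(C)(C)C=CC[C@]12C)[C@H](CO[Si](C)(C)C(C)(C)C)[C@@H]1COC(=O)C1 | intermediate
26 | (4R)-4-[(2S)-1-{[tert-butyl(dimethyl)silyl]oxy}-3-oxo-3-[(3aS,7aS)-3a,7,7-trimethyl-3a,4,7,7a-tetrahydro-1H-inden-3-yl]propan-2-yl]oxolan-2-one | O=C(C1=CC[C@H]2C(C)(C)C=CC[C@]12C)[C@H](CO[Si](C)(C)C(C)(C)C)[C@@H]1COC(=O)C1 | intermediate
27 | (4R)-4-[(2S)-1-{[tert-butyl(dimethyl)silyl]oxy}-3-oxo-3-[(1S,3aS,7aS)-4,4,7a-trimethyloctahydro-1H-inden-1-yl]propan-2-yl]oxolan-2-one | O=C([C@H]1CC[C@H]2C(C)(C)CCC[C@]12C)[C@H](CO[Si](C)(C)C(C)(C)C)[C@@H]1COC(=O)C1 | intermediate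
28 | (4R)-4-[(2R)-1-{[tert-butyl(dimethyl)silyl]oxy}-3-[(1R,3aS,7aS)-4,4,7a-trimethyloctahydro-1H-inden-1-yl]but-3-en-2-yl]oxolan-2-one | C=C([C@H]1CC[C@H]2C(C)(C)CCC[C@]12C)[C@H](CO[Si](C)(C)C(C)(C)C)[C@@H]1COC(=O)C1 | intermediate
29 | potassium lactone enolate of 28 (not isolated) | C=C([C@H]1CC[C@H]2C(C)(C)CCC[C@]12C)[C@H](CO[Si](C)(C)C(C)(C)C)[C@@H]1COC([O-])=C1.[K+] | intermediate
30 | (3S,4R)-4-[(2R)-1-{[tert-butyl(dimethyl)silyl]oxy}-3-[(1R,3aS,7aS)-4,4,7a-trimethyloctahydro-1H-inden-1-yl]but-3-en-2-yl]-3-hydroxyoxolan-2-one | C=C([C@H]1CC[C@H]2C(C)(C)CCC[C@]12C)[C@H](CO[Si](C)(C)C(C)(C)C)[C@@H]1COC(=O)[C@H]1O | intermediate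
31 | (3S,4R)-3-hydroxy-4-[(2R)-1-hydroxy-3-[(1R,3aS,7aS)-4,4,7a-trimethyloctahydro-1H-inden-1-yl]but-3-en-2-yl]oxolan-2-one | C=C([C@H]1CC[C@H]2C(C)(C)CCC[C@]12C)[C@H](CO)[C@@H]1COC(=O)[C@H]1O | intermediate
32 | [(2R)-2-[(3R,4S)-4-hydroxy-5-oxooxolan-3-yl]-3-[(1R,3aS,7aS)-4,4,7a-trimethyloctahydro-1H-inden-1-yl]but-3-en-1-yl] acetate | C=C([C@H]1CC[C@H]2C(C)(C)CCC[C@]12C)[C@H](COC(C)=O)[C@@H]1COC(=O)[C@H]1O | target

## Step count and risks

Total steps: 19. Longest linear sequence: 14 steps (steps 1–7 and 13–19); the side-chain aldehyde takes 5 steps (8–12) and joins at step 13.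

Steps most likely to fail:

**Step 6 (key annulation).** Enolization toward C2 instead of C7a, intermolecular aldol condensation of the C2 enolate with the aldehyde, or quenching of the ylide before ring closure would divert material; attack cis to the C3a substituent would give the cis-fused ring. Fallback: the two bonds are made one after the other, setting out from 9. Chemoselective Wittig methylenation of the aldehyde (Ph3P=CH2, THF, 0 °C) should give the keto alkene (2RS,3R)-2-methyl-3-(2-methylbut-3-en-2-yl)cyclopentan-1-one F1. Thermodynamic silylation (TMSCl, NaI, Et3N, MeCN) gives the tetrasubstituted silyl enol ether trimethyl{[(3S)-2-methyl-3-(2-methylbut-3-en-2-yl)cyclopent-1-en-1-yl]oxy}silane F2, which is freed from its regioisomer by chromatography. MeLi (THF, 0 °C) cleaves it to the regiodefined lithium (3S)-2-methyl-3-(2-methylbut-3-en-2-yl)cyclopent-1-en-1-olate F3, and allyl bromide alkylates this anti to the C3a substituent to give (2S,3S)-2-methyl-3-(2-methylbut-3-en-2-yl)-2-(prop-2-en-1-yl)cyclopentan-1-one F4. Ring-closing metathesis with the second-generation Grubbs catalyst (CH2Cl2, 40 °C) closes C5=C6, and the route is rejoined at 13.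

**Step 16 (methylenation).** Carbonyl olefination of the doubly branched ketone may be too slow, and long exposure to the Lewis-acidic reagent could enolize the ketone and epimerize Ca. Fallback: the methylene carbon is brought in as a methyl nucleophile, setting out from 27. MeMgBr/CeCl3 (THF, −78 °C), whose organocerium reagent should add to the ketone in preference to the lactone, gives the tertiary carbinol (4R)-4-[(2S,3RS)-1-{[tert-butyl(dimethyl)silyl]oxy}-3-hydroxy-3-[(1S,3aS,7aS)-4,4,7a-trimethyloctahydro-1H-inden-1-yl]butan-2-yl]oxolan-2-one F6. Dehydration with SOCl2/pyridine (CH2Cl2, −30 °C), which should remove the most accessible methyl hydrogen, gives the 1,1-disubstituted alkene, and the route is rejoined at 28.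

**Step 12 (Nef reaction).** Over-oxidation of the aldehyde to the acid, base-induced epimerization at Ca or β-elimination of the silyloxy group may erode the aldehyde. Fallback: the nitro group is taken down reductively, setting out from 22. SnCl2/PhSH/Et3N (MeCN, 23 °C) should reduce the primary nitro group to the aldoxime (4R)-4-[(2R)-1-{[tert-butyl(dimethyl)silyl]oxy}-3-(hydroxyimino)propan-2-yl]oxolan-2-one F5, and transoximation with aqueous glyoxylic acid (THF, 23 °C) releases the aldehyde under near-neutral conditions, so the route is rejoined at 24.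

## Further compounds

F1 | step 6 | (2RS,3R)-2-methyl-3-(2-methylbut-3-en-2-yl)cyclopentan-1-one | C=CC(C)(C)[C@@H]1CCC(=O)C1C
F2 | step 6 | trimethyl{[(3S)-2-methyl-3-(2-methylbut-3-en-2-yl)cyclopent-1-en-1-yl]oxy}silane | C=CC(C)(C)[C@@H]1CCC(O[Si](C)(C)C)=C1C
F3 | step 6 | lithium (3S)-2-methyl-3-(2-methylbut-3-en-2-yl)cyclopent-1-en-1-olate | [Li+].[O-]C1=C(C)[C@@H](CC1)C(C)(C)C=C
F4 | step 6 | (2S,3S)-2-methyl-3-(2-methylbut-3-en-2-yl)-2-(prop-2-en-1-yl)cyclopentan-1-one | C=CC[C@]1(C)C(=O)CC[C@H]1C(C)(C)C=C
F5 | step 12 | (4R)-4-[(2R)-1-{[tert-butyl(dimethyl)silyl]oxy}-3-(hydroxyimino)propan-2-yl]oxolan-2-one | ON=C[C@H](CO[Si](C)(C)C(C)(C)C)[C@@H]1COC(=O)C1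
F6 | step 16 | (4R)-4-[(2S,3RS)-1-{[tert-butyl(dimethyl)silyl]oxy}-3-hydroxy-3-[(1S,3aS,7aS)-4,4,7a-trimethyloctahydro-1H-inden-1-yl]butan-2-yl]oxolan-2-one | CC(O)([C@H]1CC[C@H]2C(C)(C)CCC[C@]12C)[C@H](CO[Si](C)(C)C(C)(C)C)[C@@H]1COC(=O)C1
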